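**Retrosynthetic overview**
1. Target 14 ⇐ dihydrobenzofuran 11 (phenol masked as acetate) by allylic hydroxylation of the isopropenyl methyl, O‑acetylation and release of the phenol.
2. 11 ⇐ chromanol 9 by ring contraction: 1,2‑shift of the ring oxygen from C2 to C3 of the cis‑4‑angeloyloxychroman‑3‑yl triflate (pyran → dihydrofuran, inversion at the migration terminus).
3. 9 ⇐ epoxide 7 + angelic acid by stereoretentive opening at the benzylic carbon; 7 ⇐ chromene 6 by Jacobsen epoxidation (both stereocentres fixed here).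
4. 6 ⇐ aryl dimethylpropargyl ether 5 (Claisen/cyclisation) ⇐ resacetophenone 2 ⇐ resorcinol + acetic acid; the C5 unit comes from 3‑chloro‑3‑methylbut‑1‑yne.
5. Ring order: benzene ring (given), pyran ring, oxirane, then contraction of the pyran to the dihydrofuran ring.

Assumption: the facial senses quoted for the (R,R)‑salen manganese catalyst and, in one fallback, for (DHQ)2PYR are taken from the parent 2,2‑dimethylchromene series; should either prove opposite, the enantiomeric catalyst or the (DHQD)2PYR ligand is used.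

**Route**

Step 1
Reactants: 1 resorcinol
Product: 2 resacetophenone 1-(2,4-dihydroxyphenyl)ethanone
Conditions: AcOH, ZnCl2, 140 °C
Reagents that add atoms: acetic acid CC(=O)O
Why: Nencki (Friedel–Crafts type) C‑acylation of resorcinol, which goes para to one hydroxyl and ortho to the other; no stereocentre is formed.

Step 2
Reactants: 2 resacetophenone; 3 3-chloro-3-methylbut-1-yne
Product: 5 2-acetyl-5-(2-methylbut-3-yn-2-yloxy)phenyl acetate, via propargyl ether phenol 4 (not isolated)
Conditions: 3 (1.5 equiv), K2CO3, KI (cat.), acetone, reflux; then Ac2O, DMAP (cat.), rt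
Reagents that add atoms: acetic anhydride CC(=O)OC(C)=O
Why: Williamson O‑alkylation of the free (non‑chelated) para hydroxyl followed by O‑acetylation of the chelated ortho hydroxyl, which protects the phenol and removes the chelate that would steer the next step to the carbon between the two oxygens.

Step 3
Reactants: 5 2-acetyl-5-(2-methylbut-3-yn-2-yloxy)phenyl acetate
Product: 6 6-acetyl-2,2-dimethyl-2H-chromen-7-yl acetate
Conditions: PhNEt2, 180 °C
Reagents that add atoms: none
Why: Aromatic propargyl Claisen rearrangement, [1,5]‑H shift and oxa‑6π ring closure; without chelate bond fixation the migration goes to the less hindered carbon para to the acetoxy group, giving the linear chromene.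

Step 4
Reactants: 6 6-acetyl-2,2-dimethyl-2H-chromen-7-yl acetate
Product: 7 (3R,4R)-6-acetyl-3,4-epoxy-2,2-dimethylchroman-7-yl acetate
Conditions: (R,R)-Mn(C36H52N2O2)Cl (Jacobsen salen complex, trivalent manganese; 5 mol %), mCPBA, NMO, CH2Cl2, −78 °C
Reagents that add atoms: mCPBA O=C(OO)c1cccc(Cl)c1
Why: Jacobsen–Katsuki epoxidation, for which 2,2‑dimethylchromenes are the best substrate class (typically over 95% ee); the (R,R) catalyst sets both oxirane carbons as (3R,4R), and the anhydrous low‑temperature protocol leaves the aryl acetate and ketone untouched.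

Step 5
Reactants: 7 (3R,4R)-epoxide; 8 angelic acid
Product: 9 (3R,4R)-7-acetoxy-6-acetyl-3-hydroxy-2,2-dimethylchroman-4-yl (Z)-2-methylbut-2-enoate (3‑OH and 4‑ester cis)
Conditions: 8 (1.3 equiv), (C6F5)2BOH (10 mol %), 4 Å MS, PhMe, −40 → 0 °C
Reagents that add atoms: none
Why: Proposed new method: borinic‑acid‑catalysed stereoretentive (SNi‑type) hydroacyloxylation of a benzylic epoxide, in which (C6F5)2BOH and 8 form the Lewis‑acidic mixed anhydride (C6F5)2B–O2CR, this binds the oxirane oxygen, the benzylic C4–O bond ionises (cation stabilised through the ring oxygen ortho to C4a), and the boron‑bound carboxylate collapses onto C4 from the face of the departing oxygen through a seven‑membered transition state, so C4 is set with retention (4R, ester cis to the 3‑OH) without base that could isomerise angelate to tiglate, and the O3‑borinate is released by exchange with 8; the closest known reaction types are SNi‑type syn openings of aryl and glycal epoxides (BF3 to syn‑fluorohydrins, AlMe3), syn acidolysis of aryl oxiranes by strong carboxylic acids in apolar solvents, and borinic‑acid‑catalysed epoxide openings.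

Step 6
Reactants: 9 cis‑hydroxy angelate
Product: 11 (2R,3R)-6-acetoxy-5-acetyl-2-(prop-1-en-2-yl)-2,3-dihydrobenzofuran-3-yl (Z)-2-methylbut-2-enoate, via C3 triflate 10 (not isolated)
Conditions: Tf2O (1.2 equiv), 2,6-di-tert-butyl-4-methylpyridine (3 equiv), CH2Cl2, −78 → 0 °C
Reagents that add atoms: none
Why: Wagner–Meerwein‑type ring contraction by 1,2‑shift of the ring oxygen, the reaction type by which activated 2,2‑dimethylchroman‑3‑ols contract to 2‑isopropenyl‑2,3‑dihydrobenzofurans and pyranoside 2‑triflates to furanoid products: the equatorial C3 triflate is antiperiplanar to the C2–O1 bond, O1 migrates to C3 with inversion (this carbon becomes C2 of the dihydrobenzofuran, R), the cis 4‑ester has neither an anti oxygen nor an anti hydrogen and so cannot participate or eliminate, the acyloxy group disfavours the competing aryl shift, and the epoxonium/tertiary cation loses a methyl proton to the hindered base to give the isopropenyl group with the ester carbon untouched (2,3‑cis).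

Step 7
Reactants: 11 cis‑dihydrobenzofuran
Product: 12 (2R,3R)-6-acetoxy-5-acetyl-2-(3-hydroxyprop-1-en-2-yl)-2,3-dihydrobenzofuran-3-yl (Z)-2-methylbut-2-enoate
Conditions: SeO2 (0.3 equiv), t-BuOOH (2 equiv), CH2Cl2, 0 °C → rt
Reagents that add atoms: tert-butyl hydroperoxide CC(C)(C)OO
Why: Riley/Sharpless selenium dioxide allylic oxidation (ene reaction then [2,3] shift), which on isopropenyl groups oxidises the methyl in preference to the hindered oxygen‑bearing methine; the electron‑poor angelate alkene and the methyl ketone are inert at room temperature and no stereocentre is touched.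

Step 8
Reactants: 12 allylic alcohol
Product: 14 target (2R,3R)-2-(3-acetoxyprop-1-en-2-yl)-5-acetyl-6-hydroxy-2,3-dihydrobenzofuran-3-yl (Z)-2-methylbut-2-enoate, via bis-acetate 13 (not isolated)
Conditions: Ac2O (1.3 equiv), pyridine, CH2Cl2, 0 °C; then MeOH, NH4OAc, MeOH–H2O 4:1, rt
Reagents that add atoms: acetic anhydride CC(=O)OC(C)=O
Why: O‑acetylation of the primary allylic alcohol followed by ammonium acetate‑mediated methanolysis, which cleaves aryl acetates selectively in the presence of alkyl esters; the near‑neutral medium avoids quinone‑methide loss of the benzylic angelate, elimination to the benzofuran and angelate‑to‑tiglate isomerisation.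

**Compound list**
1 | resorcinol (benzene-1,3-diol) | Oc1cccc(O)c1 | starting material
2 | resacetophenone, 1-(2,4-dihydroxyphenyl)ethanone | CC(=O)c1ccc(O)cc1O | intermediate
3 | 3-chloro-3-methylbut-1-yne | C#CC(C)(C)Cl | starting material
4 | 1-[2-hydroxy-4-(2-methylbut-3-yn-2-yloxy)phenyl]ethanone | CC(=O)c1ccc(OC(C)(C)C#C)cc1O | intermediate
5 | 2-acetyl-5-(2-methylbut-3-yn-2-yloxy)phenyl acetate | CC(=O)Oc1cc(OC(C)(C)C#C)ccc1C(C)=O | intermediate
6 | 6-acetyl-2,2-dimethyl-2H-chromen-7-yl acetate | CC1(C)Oc2cc(OC(C)=O)c(C(C)=O)cc2C=C1 | intermediate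
7 | (3R,4R)-6-acetyl-3,4-epoxy-2,2-dimethylchroman-7-yl acetate | CC1(C)Oc2cc(OC(C)=O)c(C(C)=O)cc2[C@H]3O[C@H]31 | intermediate
8 | angelic acid, (Z)-2-methylbut-2-enoic acid | C/C=C(/C)C(=O)O | starting material
9 | (3R,4R)-7-acetoxy-6-acetyl-3-hydroxy-2,2-dimethylchroman-4-yl (Z)-2-methylbut-2-enoate | CC1(C)Oc2cc(OC(C)=O)c(C(C)=O)cc2[C@@H](OC(=O)/C(C)=C\C)[C@H]1O | intermediate
10 | (3R,4R)-7-acetoxy-6-acetyl-2,2-dimethyl-3-(trifluoromethylsulfonyloxy)chroman-4-yl (Z)-2-methylbut-2-enoate | CC1(C)Oc2cc(OC(C)=O)c(C(C)=O)cc2[C@@H](OC(=O)/C(C)=C\C)[C@H]1OS(=O)(=O)C(F)(F)F | intermediate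
11 | (2R,3R)-6-acetoxy-5-acetyl-2-(prop-1-en-2-yl)-2,3-dihydrobenzofuran-3-yl (Z)-2-methylbut-2-enoate | C=C(C)[C@H]1Oc2cc(OC(C)=O)c(C(C)=O)cc2[C@H]1OC(=O)/C(C)=C\C | intermediate
12 | (2R,3R)-6-acetoxy-5-acetyl-2-(3-hydroxyprop-1-en-2-yl)-2,3-dihydrobenzofuran-3-yl (Z)-2-methylbut-2-enoate | C=C(CO)[C@H]1Oc2cc(OC(C)=O)c(C(C)=O)cc2[C@H]1OC(=O)/C(C)=C\C | intermediate
13 | (2R,3R)-6-acetoxy-2-(3-acetoxyprop-1-en-2-yl)-5-acetyl-2,3-dihydrobenzofuran-3-yl (Z)-2-methylbut-2-enoate | C=C(COC(C)=O)[C@H]1Oc2cc(OC(C)=O)c(C(C)=O)cc2[C@H]1OC(=O)/C(C)=C\C | intermediate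
14 | (2R,3R)-2-(3-acetoxyprop-1-en-2-yl)-5-acetyl-6-hydroxy-2,3-dihydrobenzofuran-3-yl (Z)-2-methylbut-2-enoate | C=C(COC(C)=O)[C@H]1Oc2cc(O)c(C(C)=O)cc2[C@H]1OC(=O)/C(C)=C\C | target

**Step count**
Total steps: 8. Longest linear sequence: 8 (fully linear from resorcinol).

**Steps most likely to fail**

Step 5 (the proposed new step). Risks are anti opening by free acid (trans isomer) and Lewis‑acid rearrangement of the epoxide to the chroman‑3‑one. The fallback uses known chemistry, sets out from 6 and comes back at 9. Chromene 6 is dihydroxylated under the neutral N‑oxide variant of the osmium‑catalysed asymmetric dihydroxylation (K2OsO2(OH)4 1 mol %, (DHQ)2PYR 5 mol %, NMO, acetone–H2O, 0 °C, slow addition of 6), which spares the aryl acetate, to give the (3R,4R)-cis-diol F1. Angelic acid 8 is converted with 2,4,6‑trichlorobenzoyl chloride and Et3N into the angelic 2,4,6‑trichlorobenzoic mixed anhydride F2 (Yamaguchi activation, which keeps the Z geometry). F2 with DMAP (cat.) in toluene at 0 °C acylates the less hindered benzylic 4‑OH of F1 rather than the 3‑OH next to the quaternary carbon, giving 9.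

Step 6. Risks are capture of the tertiary cation by the cis angelate carbonyl (six‑membered acyloxonium), a competing aryl shift, or loss of the ring proton to an enol ether. The fallback keeps the ring contraction but moves the angelate to the end; it sets out from 7 and comes back at 11. Epoxide 7 is opened with CF3CO2H (1.1 equiv) in toluene at −40 °C, the syn acidolysis typical of electron‑rich aryl oxiranes, to the cis-hydroxy trifluoroacetate F3. Tf2O and 2,6‑di‑tert‑butyl‑4‑methylpyridine convert F3 through its C3 triflate F4 into the ring-contracted trifluoroacetate F5; the trifluoroacetyl carbonyl is too weakly nucleophilic to trap the cation and disfavours the aryl shift further. NaHCO3 in MeOH at 0 °C removes only the trifluoroacetate to give the cis-alcohol F6, which is esterified with the mixed anhydride F2 (DMAP, toluene, 0 °C) to give 11.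

Step 7. Risks are low conversion, over‑oxidation to the enal, or attack at the C2 methine. The fallback sets out from 11 and comes back at 13. Ene‑type chlorination of the isopropenyl group (NaOCl, CeCl3·7H2O, CH2Cl2–H2O, 0 °C) gives the allylic chloride F7. Displacement with CsOAc in DMF at rt gives bis‑acetate 13, here isolated, which then enters the second stage of step 8.

**Further compounds**
F1 | step 5 | (3R,4R)-6-acetyl-3,4-dihydroxy-2,2-dimethylchroman-7-yl acetate | CC1(C)Oc2cc(OC(C)=O)c(C(C)=O)cc2[C@@H](O)[C@H]1O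
F2 | step 5 | angelic 2,4,6-trichlorobenzoic mixed anhydride | C/C=C(/C)C(=O)OC(=O)c1c(Cl)cc(Cl)cc1Cl
F3 | step 6 | (3R,4R)-7-acetoxy-6-acetyl-3-hydroxy-2,2-dimethylchroman-4-yl trifluoroacetate | CC1(C)Oc2cc(OC(C)=O)c(C(C)=O)cc2[C@@H](OC(=O)C(F)(F)F)[C@H]1O
F4 | step 6 | (3R,4R)-7-acetoxy-6-acetyl-2,2-dimethyl-3-(trifluoromethylsulfonyloxy)chroman-4-yl trifluoroacetate | CC1(C)Oc2cc(OC(C)=O)c(C(C)=O)cc2[C@@H](OC(=O)C(F)(F)F)[C@H]1OS(=O)(=O)C(F)(F)F
F5 | step 6 | (2R,3R)-6-acetoxy-5-acetyl-2-(prop-1-en-2-yl)-2,3-dihydrobenzofuran-3-yl trifluoroacetate | C=C(C)[C@H]1Oc2cc(OC(C)=O)c(C(C)=O)cc2[C@H]1OC(=O)C(F)(F)F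
F6 | step 6 | (2R,3R)-5-acetyl-3-hydroxy-2-(prop-1-en-2-yl)-2,3-dihydrobenzofuran-6-yl acetate | C=C(C)[C@H]1Oc2cc(OC(C)=O)c(C(C)=O)cc2[C@H]1O
F7 | step 7 | (2R,3R)-6-acetoxy-5-acetyl-2-(3-chloroprop-1-en-2-yl)-2,3-dihydrobenzofuran-3-yl (Z)-2-methylbut-2-enoate | C=C(CCl)[C@H]1Oc2cc(OC(C)=O)c(C(C)=O)cc2[C@H]1OC(=O)/C(C)=C\C
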